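**Plan**
- The retrosynthesis first cuts the depside ester bond between the ring A carboxyl carbon C7 and the 4-oxygen of ring B; the ring B carboxyl is traced back to a formyl group and the two ring A phenols are masked as isopropyl ethers.
- Ring A carries C7 on C1, oxygen on C2 and C4, and the pentyl chain on C6. Pentyl and carboxyl on adjacent carbons, with oxygen on C2 beside C1, is the pattern left by nucleophile-then-electrophile addition across an aryne C1≡C6, so the C6–pentyl and C1–C7 bonds are cut together.
- Forward: a symmetric trifluoroarene becomes the fluoro bis(isopropyl ether); aryne carbolithiation and carboxylation give the ring A acid; formylation of the propylresorcinol gives the ring B aldehyde; then esterification, aldehyde-to-acid oxidation and ether cleavage.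
- Both benzene rings are bought and no ring is formed; the target has no stereocentre, so no stereocontrol is needed.

Key step: step 3

Remark on the chemistry: ring A numbering of the target is used throughout (C1 bears C7, C6 bears pentyl); in this numbering the fluoroarene precursor carries fluorine on C6 and isopropoxy groups on C2 and C4.

**Step 1**
Reactants: 1 1,3,5-trifluorobenzene; 2 propan-2-ol
Product: 5 1-fluoro-3,5-diisopropoxybenzene, via sodium isopropoxide 3 (not isolated), via 1,3-difluoro-5-isopropoxybenzene 4 (not isolated)
Conditions: NaH (2.2 equiv), 2 (2.2 equiv), NMP, 0 °C; then 1, 25 → 100 °C, sealed vessel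
Reagents that add atoms: none
Why: Two successive nucleophilic aromatic substitutions (SNAr) by isopropoxide should stop at the monofluoride, because each alkoxy group replaces an inductively activating fluorine and slows the next displacement, so two equivalents of alkoxide leave the third fluorine in place.

**Step 2**
Reactants: 6 1-chloropentane
Product: 7 pentyllithium
Conditions: Li metal (2.2 equiv, about 1% Na), pentane, reflux; filter, titrate
Reagents that add atoms: lithium, [Li]
Why: Direct insertion of lithium metal into a primary C–Cl bond in a hydrocarbon solvent is the standard preparation of alkyllithiums and should give a filterable, salt-poor solution of the reagent.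

**Step 3**
Reactants: 5 1-fluoro-3,5-diisopropoxybenzene; 7 pentyllithium; 8 carbon dioxide
Product: 13 2,4-diisopropoxy-6-pentylbenzoic acid, via 2-fluoro-4,6-diisopropoxyphenyllithium 9 (not isolated), via 3,5-diisopropoxybenzyne 10 (not isolated), via 2,4-diisopropoxy-6-pentylphenyllithium 11 (not isolated), via lithium 2,4-diisopropoxy-6-pentylbenzoate 12 (not isolated)
Conditions: 7 (3 equiv), THF/pentane, −78 °C, 1 h; −78 → −10 °C; then 8 (dry gas), −78 °C → rt; 1 M HCl
Reagents that add atoms: none
Why: Pentyllithium removes the proton on C1 of 5, which is flanked by fluorine and an isopropoxy group, to give 9, and on warming 9 loses LiF to form aryne 10 (C1≡C6, isopropoxy oxygen on C2). A second equivalent of pentyllithium adds at C6, the aryne terminus remote from oxygen, so that the carbanion develops at C1 beside the inductively withdrawing, lithium-coordinating C2 oxygen; the resulting aryllithium 11 captures CO2 at C1 to give carboxylate 12, and acidification gives 13. The closest known reaction type is carbolithiation of 3-alkoxybenzynes generated from 3-haloaryl ethers by alkyllithiums, followed by electrophilic trapping of the ortho-alkoxy aryllithium. No ring is closed and no stereocentre is formed. The step needs site-selective deprotonation and regioselective addition to the unsymmetrical aryne: the first is secured by the combined acidifying effect of fluorine and oxygen on the C–H between them and by the bulk of the isopropyl groups, which disfavours metalation between the two oxygens, and the second by the polarisation of the aryne by the C2 alkoxy group. Excess pentyllithium should outcompete aryllithiums 9 and 11 for the aryne and so suppress biaryl formation.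

**Step 4**
Reactants: 14 5-propylbenzene-1,3-diol
Product: 16 2,4-dihydroxy-6-propylbenzaldehyde, via (2,4-dihydroxy-6-propylbenzylidene)dimethyliminium chloride 15 (not isolated)
Conditions: POCl3 (1.2 equiv), DMF, 0 °C → rt; then H2O, 50 °C
Reagents that add atoms: N,N-dimethylformamide, CN(C)C=O; water, O
Why: In this Vilsmeier–Haack formylation the chloroiminium electrophile should attack the resorcinol para to one hydroxyl and ortho to the other (next to the propyl group), the site favoured over the more hindered carbon between the two hydroxyls, and hydrolysis of iminium salt 15 releases the aldehyde.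

**Step 5**
Reactants: 13 2,4-diisopropoxy-6-pentylbenzoic acid; 16 2,4-dihydroxy-6-propylbenzaldehyde
Product: 18 4-formyl-3-hydroxy-5-propylphenyl 2,4-diisopropoxy-6-pentylbenzoate, via 2,4-diisopropoxy-6-pentylbenzoic trifluoroacetic anhydride 17 (not isolated)
Conditions: (CF3CO)2O (2 equiv), toluene, rt; aq NaHCO3 work-up
Reagents that add atoms: none
Why: In this mixed-anhydride esterification (the trifluoroacetic anhydride method of depside coupling) anhydride 17 should ionise to an acylium ion stabilised by the two alkoxy groups, which bypasses the steric shielding of the di-ortho-substituted carboxyl and acylates the free 4-hydroxyl, the 2-hydroxyl being held in a hydrogen bond to the neighbouring formyl group.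

**Step 6**
Reactants: 18 4-formyl-3-hydroxy-5-propylphenyl 2,4-diisopropoxy-6-pentylbenzoate
Product: 19 4-[(2,4-diisopropoxy-6-pentylbenzoyl)oxy]-2-hydroxy-6-propylbenzoic acid
Conditions: NaClO2, NaH2PO4, 2-methyl-2-butene (excess), t-BuOH/THF/H2O, 0 °C → rt
Reagents that add atoms: sodium chlorite, [Na+].[O-]Cl=O
Why: The Pinnick chlorite oxidation should convert the hydrogen-bonded salicylaldehyde into the acid under buffered, mildly acidic conditions that leave the aryl ester and the isopropyl ethers untouched, while 2-methyl-2-butene consumes the hypochlorous acid that could otherwise chlorinate the alkoxy-substituted ring.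

**Step 7**
Reactants: 19 4-[(2,4-diisopropoxy-6-pentylbenzoyl)oxy]-2-hydroxy-6-propylbenzoic acid
Product: 20 4-[(2,4-dihydroxy-6-pentylbenzoyl)oxy]-2-hydroxy-6-propylbenzoic acid
Conditions: BCl3 (1 M in CH2Cl2, 6 equiv), CH2Cl2, −78 → 0 °C; then ice-water
Reagents that add atoms: none
Why: In this Lewis-acid dealkylation of aryl isopropyl ethers, boron coordinates each ether oxygen (helped at C2 by chelation to the ester carbonyl) and chloride removes the secondary alkyl group as 2-chloropropane at low temperature, conditions under which the aryl ester and the salicylic acid unit are expected to persist.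

**Compound list**
1 | 1,3,5-trifluorobenzene | Fc1cc(F)cc(F)c1 | starting material
2 | propan-2-ol | CC(C)O | starting material
3 | sodium isopropoxide | CC(C)[O-].[Na+] | intermediate
4 | 1,3-difluoro-5-isopropoxybenzene | CC(C)Oc1cc(F)cc(F)c1 | intermediate
5 | 1-fluoro-3,5-diisopropoxybenzene | CC(C)Oc1cc(F)cc(OC(C)C)c1 | intermediate
6 | 1-chloropentane | CCCCCCl | starting material
7 | pentyllithium | [Li]CCCCC | intermediate
8 | carbon dioxide | O=C=O | starting material
9 | 2-fluoro-4,6-diisopropoxyphenyllithium | [Li]c1c(F)cc(OC(C)C)cc1OC(C)C | intermediate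
10 | 3,5-diisopropoxybenzyne (3,5-diisopropoxy-1,2-didehydrobenzene) | CC(C)OC1=CC(OC(C)C)=CC#C1 | intermediate
11 | 2,4-diisopropoxy-6-pentylphenyllithium | [Li]c1c(CCCCC)cc(OC(C)C)cc1OC(C)C | intermediate
12 | lithium 2,4-diisopropoxy-6-pentylbenzoate | [Li+].[O-]C(=O)c1c(CCCCC)cc(OC(C)C)cc1OC(C)C | intermediate
13 | 2,4-diisopropoxy-6-pentylbenzoic acid | CCCCCc1cc(OC(C)C)cc(OC(C)C)c1C(=O)O | intermediate
14 | 5-propylbenzene-1,3-diol | CCCc1cc(O)cc(O)c1 | starting material
15 | (2,4-dihydroxy-6-propylbenzylidene)dimethyliminium chloride | CCCc1cc(O)cc(O)c1C=[N+](C)C.[Cl-] | intermediate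
16 | 2,4-dihydroxy-6-propylbenzaldehyde | CCCc1cc(O)cc(O)c1C=O | intermediate
17 | 2,4-diisopropoxy-6-pentylbenzoic trifluoroacetic anhydride | CCCCCc1cc(OC(C)C)cc(OC(C)C)c1C(=O)OC(=O)C(F)(F)F | intermediate
18 | 4-formyl-3-hydroxy-5-propylphenyl 2,4-diisopropoxy-6-pentylbenzoate | CCCCCc1cc(OC(C)C)cc(OC(C)C)c1C(=O)Oc1cc(O)c(C=O)c(CCC)c1 | intermediate
19 | 4-[(2,4-diisopropoxy-6-pentylbenzoyl)oxy]-2-hydroxy-6-propylbenzoic acid | CCCCCc1cc(OC(C)C)cc(OC(C)C)c1C(=O)Oc1cc(O)c(C(=O)O)c(CCC)c1 | intermediate
20 | 4-[(2,4-dihydroxy-6-pentylbenzoyl)oxy]-2-hydroxy-6-propylbenzoic acid | CCCCCc1cc(O)cc(O)c1C(=O)Oc1cc(O)c(C(=O)O)c(CCC)c1 | target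

**Step count:** 7 steps in total. The longest linear sequence is 5 steps (steps 1, 3, 5, 6, 7).

**Steps most likely to fail**

Step 3. Metalation between the two oxygens could compete with metalation beside fluorine, and aryllithium species could add to the aryne to give biaryls; both would erode the yield of the carboxylated adduct. The fallback sets out from 5 and reaches the same aryllithium without an aryne. Kumada coupling of 5 with commercial pentylmagnesium bromide under NiCl2(dppp) catalysis in THF should replace fluorine by pentyl and give 1,3-diisopropoxy-5-pentylbenzene F1. N-Bromosuccinimide in acetonitrile should brominate F1 para to one alkoxy group and next to the pentyl chain, giving 2-bromo-1,5-diisopropoxy-3-pentylbenzene F2. Bromine–lithium exchange of F2 with n-BuLi in THF at −78 °C then gives aryllithium 11, where the route is rejoined; carboxylation and acidification as in step 3 lead through 12 to 13.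

Step 5. The doubly ortho-substituted acid may be activated sluggishly, and acylation may spill over to the chelated 2-hydroxyl or to ring carbon. The fallback sets out from 16 and 13 and moves ring B to the acid oxidation level before the coupling. Pinnick oxidation of 16 should give 2,4-dihydroxy-6-propylbenzoic acid F3, and carboxylate-selective alkylation with benzyl bromide and KHCO3 in DMF should give benzyl 2,4-dihydroxy-6-propylbenzoate F4. Acid 13 is converted with oxalyl chloride and catalytic DMF into 2,4-diisopropoxy-6-pentylbenzoyl chloride F5, which should acylate the more acidic, unchelated 4-hydroxyl of F4 with K2CO3 in acetone to give benzyl 4-[(2,4-diisopropoxy-6-pentylbenzoyl)oxy]-2-hydroxy-6-propylbenzoate F6. Hydrogenolysis of F6 (H2, Pd/C, ethyl acetate) returns to the route at 19.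

Step 7. The Lewis acid may break the depside ester linkage or decarboxylate ring B, or the unchelated C4 ether may be cleaved incompletely. The fallback sets out from 13 and exchanges the ring A ethers for benzyl ethers before the coupling, so that the last step is a neutral hydrogenolysis. BCl3 on 13 should give 2,4-dihydroxy-6-pentylbenzoic acid F7; benzyl bromide and K2CO3 in DMF should give benzyl 2,4-bis(benzyloxy)-6-pentylbenzoate F8; saponification with KOH in aqueous dioxane should give 2,4-bis(benzyloxy)-6-pentylbenzoic acid F9. Coupling of F9 with 16 by trifluoroacetic anhydride in toluene proceeds through 2,4-bis(benzyloxy)-6-pentylbenzoic trifluoroacetic anhydride F10 and should give 4-formyl-3-hydroxy-5-propylphenyl 2,4-bis(benzyloxy)-6-pentylbenzoate F11. Pinnick oxidation should give 4-{[2,4-bis(benzyloxy)-6-pentylbenzoyl]oxy}-2-hydroxy-6-propylbenzoic acid F12, and hydrogenolysis of F12 (H2, Pd/C, ethyl acetate) returns to the route at 20.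

**Further compounds**
F1 | step 3 | 1,3-diisopropoxy-5-pentylbenzene | CCCCCc1cc(OC(C)C)cc(OC(C)C)c1
F2 | step 3 | 2-bromo-1,5-diisopropoxy-3-pentylbenzene | CCCCCc1cc(OC(C)C)cc(OC(C)C)c1Br
F3 | step 5 | 2,4-dihydroxy-6-propylbenzoic acid | CCCc1cc(O)cc(O)c1C(=O)O
F4 | step 5 | benzyl 2,4-dihydroxy-6-propylbenzoate | CCCc1cc(O)cc(O)c1C(=O)OCc1ccccc1
F5 | step 5 | 2,4-diisopropoxy-6-pentylbenzoyl chloride | CCCCCc1cc(OC(C)C)cc(OC(C)C)c1C(Cl)=O
F6 | step 5 | benzyl 4-[(2,4-diisopropoxy-6-pentylbenzoyl)oxy]-2-hydroxy-6-propylbenzoate | CCCCCc1cc(OC(C)C)cc(OC(C)C)c1C(=O)Oc1cc(O)c(C(=O)OCc2ccccc2)c(CCC)c1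
F7 | step 7 | 2,4-dihydroxy-6-pentylbenzoic acid | CCCCCc1cc(O)cc(O)c1C(=O)O
F8 | step 7 | benzyl 2,4-bis(benzyloxy)-6-pentylbenzoate | CCCCCc1cc(OCc2ccccc2)cc(OCc2ccccc2)c1C(=O)OCc1ccccc1
F9 | step 7 | 2,4-bis(benzyloxy)-6-pentylbenzoic acid | CCCCCc1cc(OCc2ccccc2)cc(OCc2ccccc2)c1C(=O)O
F10 | step 7 | 2,4-bis(benzyloxy)-6-pentylbenzoic trifluoroacetic anhydride | CCCCCc1cc(OCc2ccccc2)cc(OCc2ccccc2)c1C(=O)OC(=O)C(F)(F)F
F11 | step 7 | 4-formyl-3-hydroxy-5-propylphenyl 2,4-bis(benzyloxy)-6-pentylbenzoate | CCCCCc1cc(OCc2ccccc2)cc(OCc2ccccc2)c1C(=O)Oc1cc(O)c(C=O)c(CCC)c1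
F12 | step 7 | 4-{[2,4-bis(benzyloxy)-6-pentylbenzoyl]oxy}-2-hydroxy-6-propylbenzoic acid | CCCCCc1cc(OCc2ccccc2)cc(OCc2ccccc2)c1C(=O)Oc1cc(O)c(C(=O)O)c(CCC)c1
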